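**Strategy.** Numbering the arene C1–C6 (C1 bears the chain) and the chain C7(=C14H2)–C8(O)–C9–C10=C11, the C8–C9 unit sits between two alkenyl carbons, C7 and C10, and C8 carries oxygen. The route therefore rests on cutting C7–C8 and C9–C10. A vinyl group on boron accepts the 1-arylvinyl group at C8 by a palladium-induced 1,2-metalate shift and an isobutenyl electrophile at C9. This should give the whole C7–C11 chain and the C8 stereocentre in one operation, with boron as the latent C8 oxygen. The precursor is a 1-arylvinyl pinacol boronate whose benzene ring already carries differentiated meta oxygens (OMe, OSi(iPr)3) flanking the C4 methyl.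

Key step: step 8

Remark on the chemistry: the two meta oxygens are differentiated before the coupling, not after it. After the coupling the C8 alkoxide would be a 3-oxido-1,5-diene, open to anionic oxy-Cope rearrangement under hot thiolate demethylation.

Assumption: which antipode of the MandyPhos ligand gives the S boronate is to be fixed in a trial run by Mosher ester analysis of the derived alcohol; both antipodes are available.

Step 1
Reactants: 1 3,5-dimethoxy-4-methylbenzoic acid
Product: 2 1-(3,5-dimethoxy-4-methylphenyl)ethanone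
Conditions: MeLi (2.2 equiv), THF, 0 °C to rt; then inverse quench into cold aq HCl
Reagents that add atoms: methyllithium, [Li]C
Why: Addition of an organolithium to a lithium carboxylate (methyl ketone synthesis from a carboxylic acid) should stop at the ketone stage because the dilithium gem-diolate is stable until the acidic quench.

Step 2
Reactants: 2 1-(3,5-dimethoxy-4-methylphenyl)ethanone
Product: 3 1-(3-hydroxy-5-methoxy-4-methylphenyl)ethanone
Conditions: NaSEt (3 equiv), DMF, 120 °C; then aq HCl
Reagents that add atoms: none
Why: SN2 O-demethylation of an aryl methyl ether by thiolate should stop after one of the two symmetry-equivalent methoxy groups, because the phenoxide formed deactivates the remaining ether, and the weakly basic thiolate leaves the methyl ketone alone.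

Step 3
Reactants: 3 1-(3-hydroxy-5-methoxy-4-methylphenyl)ethanone
Product: 4 1-[3-methoxy-4-methyl-5-(triisopropylsilyloxy)phenyl]ethanone
Conditions: iPr3SiCl, imidazole, DMF, rt
Reagents that add atoms: triisopropylsilyl chloride, CC(C)[Si](Cl)(C(C)C)C(C)C
Why: Imidazole-mediated silylation of a phenol should give the aryl triisopropylsilyl ether, chosen because it withstands the bases, the organolithium and the perborate used later.

Step 4
Reactants: 4 1-[3-methoxy-4-methyl-5-(triisopropylsilyloxy)phenyl]ethanone
Product: 6 1-[3-methoxy-4-methyl-5-(triisopropylsilyloxy)phenyl]vinyl trifluoromethanesulfonate, via potassium enolate 5 (not isolated)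
Conditions: KN(SiMe3)2 (1.05 equiv), THF, −78 °C; then PhNTf2, −78 to 0 °C
Reagents that add atoms: N-phenylbis(trifluoromethanesulfonimide), O=S(=O)(N(c1ccccc1)S(=O)(=O)C(F)(F)F)C(F)(F)F
Why: Enol triflate formation by O-sulfonylation of the only possible enolate of the methyl ketone should be clean at low temperature with no excess base, which avoids elimination to the arylalkyne.

Step 5
Reactants: 6 1-[3-methoxy-4-methyl-5-(triisopropylsilyloxy)phenyl]vinyl trifluoromethanesulfonate
Product: 7 2-{1-[3-methoxy-4-methyl-5-(triisopropylsilyloxy)phenyl]vinyl}-4,4,5,5-tetramethyl-1,3,2-dioxaborolane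
Conditions: B2pin2, PdCl2(PPh3)2 (3 mol %), PPh3 (6 mol %), KOPh, toluene, 50 °C
Reagents that add atoms: bis(pinacolato)diboron, CC1(C)OB(B2OC(C)(C)C(C)(C)O2)OC1(C)C
Why: Miyaura borylation of a 1-alkenyl triflate should work under the mild phenoxide conditions established for this substrate class, which suppress coupling of the product boronate with unreacted triflate.

Step 6
Reactants: 8 isobutyraldehyde
Product: 9 2-methylprop-1-enyl trifluoromethanesulfonate
Conditions: Tf2O, 2,6-di-tert-butyl-4-methylpyridine, CH2Cl2, 0 °C to reflux; distil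
Reagents that add atoms: trifluoromethanesulfonic anhydride, O=S(=O)(OS(=O)(=O)C(F)(F)F)C(F)(F)F
Why: Vinyl triflate synthesis from an enolisable aldehyde (O-triflation, then elimination by a hindered non-nucleophilic pyridine) can give only one alkene isomer here, since the enol carbon carries two methyl groups.

Step 7
Reactants: 10 tetravinylstannane
Product: 11 vinyllithium
Conditions: n-BuLi (4 equiv), pentane, rt; filter the precipitate under Ar, wash with pentane, dissolve in THF, titrate
Reagents that add atoms: n-butyllithium, [Li]CCCC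
Why: Tin–lithium exchange should be driven by precipitation of vinyllithium from pentane and gives the halide-free reagent that the coupling requires.

Step 8
Reactants: 7 2-{1-[3-methoxy-4-methyl-5-(triisopropylsilyloxy)phenyl]vinyl}-4,4,5,5-tetramethyl-1,3,2-dioxaborolane; 11 vinyllithium; 9 2-methylprop-1-enyl trifluoromethanesulfonate
Product: 13 (S)-2-{2-[3-methoxy-4-methyl-5-(triisopropylsilyloxy)phenyl]-6-methylhepta-1,5-dien-3-yl}-4,4,5,5-tetramethyl-1,3,2-dioxaborolane, via lithium bis(alkenyl)borate 12 (not isolated)
Conditions: 7, 11 (1.0 equiv), Et2O/THF, 0 °C to rt, evaporate; then Pd(OAc)2 (2 mol %), MandyPhos ligand 1,1'-bis[bis(4-methoxy-3,5-dimethylphenyl)phosphino]-2,2'-bis[α-(dimethylamino)benzyl]ferrocene (2.4 mol %, antipode giving S), 9 (1.2 equiv), THF, 60 °C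
Reagents that add atoms: none
Why: Vinyllithium adds to boron to give the bis(alkenyl) ate complex, and oxidative addition of the triflate to zerovalent palladium gives a cationic isobutenyl complex of divalent palladium that binds the unsubstituted vinyl group. The 1-arylvinyl group then shifts from boron to C8 anti to the metal while palladium takes C9 (metal-induced 1,2-metalate shift), and reductive elimination forms C9–C10, so that C7–C8 and C9–C10 are made in one operation. The closest known reaction type is the enantioselective Pd/MandyPhos conjunctive cross-coupling of bis(alkenyl)boron ate complexes with triflates to give allylic boronates, of which an alpha-aryl migrating alkenyl group is a demanding member. No ring is closed. The C8 stereocentre is controlled by the chiral bisphosphine, which decides the face of the vinyl group that palladium binds before the stereospecific anti migration, the antipode being chosen to give S. The step needs activation of the vinyl group in preference to the arylvinyl group and conjunctive coupling in preference to direct Suzuki-type transfer, which the 1,1-disubstitution of the arylvinyl group, the halide-free ate complex and the triflate electrophile should secure.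

Step 9
Reactants: 13 (S)-2-{2-[3-methoxy-4-methyl-5-(triisopropylsilyloxy)phenyl]-6-methylhepta-1,5-dien-3-yl}-4,4,5,5-tetramethyl-1,3,2-dioxaborolane
Product: 14 (S)-2-[3-methoxy-4-methyl-5-(triisopropylsilyloxy)phenyl]-6-methylhepta-1,5-dien-3-ol
Conditions: NaBO3·4H2O, THF/H2O, rt
Reagents that add atoms: sodium perborate (peroxoborate dimer, water of crystallisation omitted), [Na+].[Na+].O[B-]1(O)OO[B-](O)(O)OO1
Why: Oxidation of a carbon–boron bond by peroxide proceeds by 1,2-migration from boron to oxygen with retention, so C8 should keep its S configuration, and mildly basic perborate should neither epoxidise the alkenes nor cleave the aryl silyl ether.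

Step 10
Reactants: 14 (S)-2-[3-methoxy-4-methyl-5-(triisopropylsilyloxy)phenyl]-6-methylhepta-1,5-dien-3-ol; 15 angelic acid
Product: 17 (S)-2-[3-methoxy-4-methyl-5-(triisopropylsilyloxy)phenyl]-6-methylhepta-1,5-dien-3-yl (Z)-2-methylbut-2-enoate, via angeloyl 2,4,6-trichlorobenzoyl anhydride 16 (not isolated)
Conditions: 15 (3 equiv), 2,4,6-Cl3C6H2COCl (3 equiv), Et3N (3 equiv), toluene, rt; then 14, toluene, 75 °C
Reagents that add atoms: none
Why: Yamaguchi-type mixed-anhydride esterification should deliver the angeloyl group because the alcohol attacks the unshielded carbonyl, and leaving out a nucleophilic pyridine catalyst avoids the addition–elimination that turns angelate into tiglate; C8 is untouched since only its O–H bond reacts.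

Step 11
Reactants: 17 (S)-2-[3-methoxy-4-methyl-5-(triisopropylsilyloxy)phenyl]-6-methylhepta-1,5-dien-3-yl (Z)-2-methylbut-2-enoate
Product: 18 (S)-2-(3-hydroxy-5-methoxy-4-methylphenyl)-6-methylhepta-1,5-dien-3-yl (Z)-2-methylbut-2-enoate
Conditions: Bu4NF, AcOH (1:1), THF, 0 °C
Reagents that add atoms: none
Why: Fluoride-mediated cleavage of an aryl silyl ether is fast at 0 °C, and buffering with acetic acid should keep the medium from becoming basic enough to isomerise or transfer the angelate.

Step 12
Reactants: 18 (S)-2-(3-hydroxy-5-methoxy-4-methylphenyl)-6-methylhepta-1,5-dien-3-yl (Z)-2-methylbut-2-enoate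
Product: 20 (S)-2-(2,5-dihydroxy-3-methoxy-4-methylphenyl)-6-methylhepta-1,5-dien-3-yl (Z)-2-methylbut-2-enoate, via para-quinone 19 (not isolated)
Conditions: (KSO3)2NO (2.5 equiv), aq KH2PO4, acetone, 0 °C; then EtOAc, aq Na2S2O4, Ar, rt
Reagents that add atoms: potassium nitrosodisulfonate, [K+].[K+].[O]N(S(=O)(=O)[O-])S(=O)(=O)[O-]
Why: In the Teuber oxidation the phenoxyl radical should be trapped by a second nitroxide at the free para carbon C2 (ortho C4 is blocked by methyl) and lose imidodisulfonate to give the para-quinone, which dithionite reduces at once to the hydroquinone without touching alkenes, ester or C8.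

**Compound list**

1 | 3,5-dimethoxy-4-methylbenzoic acid | COc1cc(C(=O)O)cc(OC)c1C | starting material
2 | 1-(3,5-dimethoxy-4-methylphenyl)ethanone | CC(=O)c1cc(OC)c(C)c(OC)c1 | intermediate
3 | 1-(3-hydroxy-5-methoxy-4-methylphenyl)ethanone | CC(=O)c1cc(O)c(C)c(OC)c1 | intermediate
4 | 1-[3-methoxy-4-methyl-5-(triisopropylsilyloxy)phenyl]ethanone | CC(=O)c1cc(OC)c(C)c(O[Si](C(C)C)(C(C)C)C(C)C)c1 | intermediate
5 | potassium enolate of 4 | [K+].C=C([O-])c1cc(OC)c(C)c(O[Si](C(C)C)(C(C)C)C(C)C)c1 | intermediate
6 | 1-[3-methoxy-4-methyl-5-(triisopropylsilyloxy)phenyl]vinyl trifluoromethanesulfonate | C=C(OS(=O)(=O)C(F)(F)F)c1cc(OC)c(C)c(O[Si](C(C)C)(C(C)C)C(C)C)c1 | intermediate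
7 | 2-{1-[3-methoxy-4-methyl-5-(triisopropylsilyloxy)phenyl]vinyl}-4,4,5,5-tetramethyl-1,3,2-dioxaborolane | C=C(B1OC(C)(C)C(C)(C)O1)c1cc(OC)c(C)c(O[Si](C(C)C)(C(C)C)C(C)C)c1 | intermediate
8 | isobutyraldehyde | CC(C)C=O | starting material
9 | 2-methylprop-1-enyl trifluoromethanesulfonate | CC(C)=COS(=O)(=O)C(F)(F)F | intermediate
10 | tetravinylstannane | C=C[Sn](C=C)(C=C)C=C | starting material
11 | vinyllithium | [Li]C=C | intermediate
12 | lithium [1-arylvinyl](vinyl)(pinacolato)borate, aryl = 3-methoxy-4-methyl-5-(triisopropylsilyloxy)phenyl | [Li+].C=C[B-]1(OC(C)(C)C(C)(C)O1)C(=C)c1cc(OC)c(C)c(O[Si](C(C)C)(C(C)C)C(C)C)c1 | intermediate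
13 | (S)-2-{2-[3-methoxy-4-methyl-5-(triisopropylsilyloxy)phenyl]-6-methylhepta-1,5-dien-3-yl}-4,4,5,5-tetramethyl-1,3,2-dioxaborolane | C=C(c1cc(OC)c(C)c(O[Si](C(C)C)(C(C)C)C(C)C)c1)[C@H](CC=C(C)C)B1OC(C)(C)C(C)(C)O1 | intermediate
14 | (S)-2-[3-methoxy-4-methyl-5-(triisopropylsilyloxy)phenyl]-6-methylhepta-1,5-dien-3-ol | C=C(c1cc(OC)c(C)c(O[Si](C(C)C)(C(C)C)C(C)C)c1)[C@H](CC=C(C)C)O | intermediate
15 | angelic acid, (Z)-2-methylbut-2-enoic acid | C/C=C(/C)C(=O)O | starting material
16 | angeloyl 2,4,6-trichlorobenzoyl anhydride | C/C=C(/C)C(=O)OC(=O)c1c(Cl)cc(Cl)cc1Cl | intermediate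
17 | (S)-2-[3-methoxy-4-methyl-5-(triisopropylsilyloxy)phenyl]-6-methylhepta-1,5-dien-3-yl (Z)-2-methylbut-2-enoate | C=C(c1cc(OC)c(C)c(O[Si](C(C)C)(C(C)C)C(C)C)c1)[C@H](CC=C(C)C)OC(=O)/C(C)=C\C | intermediate
18 | (S)-2-(3-hydroxy-5-methoxy-4-methylphenyl)-6-methylhepta-1,5-dien-3-yl (Z)-2-methylbut-2-enoate | C=C(c1cc(OC)c(C)c(O)c1)[C@H](CC=C(C)C)OC(=O)/C(C)=C\C | intermediate
19 | (S)-2-(5-methoxy-4-methyl-3,6-dioxocyclohexa-1,4-dien-1-yl)-6-methylhepta-1,5-dien-3-yl (Z)-2-methylbut-2-enoate | C=C(C1=CC(=O)C(C)=C(OC)C1=O)[C@H](CC=C(C)C)OC(=O)/C(C)=C\C | intermediate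
20 | (S)-2-(2,5-dihydroxy-3-methoxy-4-methylphenyl)-6-methylhepta-1,5-dien-3-yl (Z)-2-methylbut-2-enoate | C=C(c1cc(O)c(C)c(OC)c1O)[C@H](CC=C(C)C)OC(=O)/C(C)=C\C | target

**Step count.** Total: 12 steps. Longest linear sequence: 10 steps (steps 1–5 and 8–12); steps 6 and 7 supply the two coupling partners.

**Steps most likely to fail**

Step 8. The ate complex may hand an alkenyl group directly to palladium (Suzuki-type transfer), palladium may engage the arylvinyl group, or the facial discrimination at the vinyl group may be poor. The fallback reaches the same allylic boronate by lithiation–borylation; it sets out from boronate 7 and comes back at 13. Commercial 4-methylpent-3-en-1-ol is carbamoylated (iPr2NCOCl, Et3N, toluene, reflux) to 4-methylpent-3-en-1-yl N,N-diisopropylcarbamate F1. s-BuLi with (+)-sparteine in Et2O at −78 °C should remove the pro-R proton next to oxygen and give the configurationally stable (R)-lithiated carbamate F2. Boronate 7 adds with retention to give the boron ate complex F3. Warming with MgBr2·OEt2 should make the arylvinyl group migrate with inversion and expel the carbamate, which gives 13 with the S configuration.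

Step 12. The nitroxide may couple at the open ortho carbon C6 in place of the flanked para carbon C2, or the transient alkenylquinone may be lost by cycloaddition or conjugate addition before it is reduced. The fallback uses an ionic two-electron oxidation through a masked quinone; it sets out from phenol 18 and comes back at quinone 19. PhI(OAc)2 (2.2 equiv) in MeOH at 0 °C should oxidise 18, by way of the para-methoxyphenol F4 (not isolated), to the quinone monoketal F5, in which methanol has added at C2 under charge control. Dilute aqueous oxalic acid in THF unmasks 19, which is reduced with Na2S2O4 as in step 12.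

Step 10. Acylation of the hindered allylic alcohol may be slow enough for the activated angeloyl unit to isomerise from Z to E, so that tiglate is carried along. The fallback builds the Z alkene on the ester; it sets out from alcohol 14 and comes back at 17. Esterification of 14 with 2-[bis(2,2,2-trifluoroethoxy)phosphoryl]propanoic acid (DCC, catalytic DMAP, CH2Cl2) gives the phosphonate ester F6, a mixture of epimers at the phosphorus-bearing carbon that is of no consequence. Still–Gennari olefination with acetaldehyde (KN(SiMe3)2, 18-crown-6, THF, −78 °C) should then give the Z-configured 2-methylbut-2-enoate 17.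

**Further compounds**

F1 | step 8 | 4-methylpent-3-en-1-yl N,N-diisopropylcarbamate | CC(C)=CCCOC(=O)N(C(C)C)C(C)C
F2 | step 8 | (R)-1-lithio-4-methylpent-3-en-1-yl N,N-diisopropylcarbamate, (+)-sparteine complex | [Li][C@H](CC=C(C)C)OC(=O)N(C(C)C)C(C)C
F3 | step 8 | lithium ate complex of 7 with F2 | [Li+].C=C(c1cc(OC)c(C)c(O[Si](C(C)C)(C(C)C)C(C)C)c1)[B-]1(OC(C)(C)C(C)(C)O1)[C@H](CC=C(C)C)OC(=O)N(C(C)C)C(C)C
F4 | step 12 | (S)-2-(5-hydroxy-2,3-dimethoxy-4-methylphenyl)-6-methylhepta-1,5-dien-3-yl (Z)-2-methylbut-2-enoate | C=C(c1cc(O)c(C)c(OC)c1OC)[C@H](CC=C(C)C)OC(=O)/C(C)=C\C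
F5 | step 12 | (S)-2-(5,6,6-trimethoxy-4-methyl-3-oxocyclohexa-1,4-dien-1-yl)-6-methylhepta-1,5-dien-3-yl (Z)-2-methylbut-2-enoate | O=C1C=C(C(=C)[C@H](CC=C(C)C)OC(=O)/C(C)=C\C)C(OC)(OC)C(OC)=C1C
F6 | step 10 | (S)-2-[3-methoxy-4-methyl-5-(triisopropylsilyloxy)phenyl]-6-methylhepta-1,5-dien-3-yl 2-[bis(2,2,2-trifluoroethoxy)phosphoryl]propanoate | C=C(c1cc(OC)c(C)c(O[Si](C(C)C)(C(C)C)C(C)C)c1)[C@H](CC=C(C)C)OC(=O)C(C)P(=O)(OCC(F)(F)F)OCC(F)(F)F
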